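Numbering used: ring A = C1–C5 + C10 (C4 gem-dimethyl), ring B = C5–C10 (C8=C9), chain C11–C16, butenolide C16–C19 (C19 = C=O), C20 = CH2OH on C17, C25 = CH2OH on C13.
Butenolide (last ring): acylation/intramolecular Wittig of the C16 α-hydroxy ketone with Ph3P=C=C=O; C16 (R) and C15–C16 come from RAMP-hydrazone alkylation of 2,2-dimethyl-1,3-dioxan-5-one.
C12–C13 by B-alkyl Suzuki coupling of a decalin ethylborane with an (E)-vinyl iodide (syn-hydrostannation of a but-2-yne-1,4-diol unit fixes C13=C14); C9–C11 by vinylation of the C9 enol triflate.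
Decalin: rings A and B are closed in one operation from an acyclic keto-enal, C5–C10 first (ring A), then C7–C8 (ring B); the resulting C7=C8–C9=O enone is turned into the C8=C9 triflate by 1,4-reduction/triflation.
Enabling feature: C9 of ring B can hold a ketone oxygen that makes both its ring B neighbours C8 and C10 nucleophilic, while C5–C6–C7 of ring B can be an enal (electrophilic at C5 and C7) hung on the quaternary C4 of ring A, which has no hydrogen to lose.

Key step: step 6

Step 1
Reactants: 1 pentan-3-one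
Product: 2 1,1-dimethyl-2-(pentan-3-ylidene)hydrazine
Conditions: H2NNMe2 (1.2 equiv), AcOH (cat.), EtOH, reflux
Reagents that add atoms: 1,1-dimethylhydrazine, CN(C)N
Why: Hydrazone condensation masks the ketone against the later hydride reduction and allows clean mono-C-alkylation through the azaenolate (Corey–Enders hydrazone chemistry).

Step 2
Reactants: 3 2-methylpropanenitrile; 4 1,3-dibromopropane
Product: 6 5-bromo-2,2-dimethylpentanenitrile, via lithiated nitrile 5 (not isolated)
Conditions: LiN(i-Pr)2 (1.05 equiv), THF, −78 °C; then added to 4 (3 equiv), THF, −78 °C → rt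
Reagents that add atoms: none
Why: SN2 alkylation of the tertiary nitrile-stabilised carbanion builds the quaternary C4 with its gem-dimethyl group, and the excess of dibromide should suppress double displacement.

Step 3
Reactants: 2 1,1-dimethyl-2-(pentan-3-ylidene)hydrazine; 6 5-bromo-2,2-dimethylpentanenitrile
Product: 8 7-(2,2-dimethylhydrazinylidene)-2,2,6-trimethylnonanenitrile, via lithium azaenolate 7 (not isolated)
Conditions: LiN(i-Pr)2 (1.05 equiv), THF, 0 °C; then 6, −78 °C → rt
Reagents that add atoms: none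
Why: Corey–Enders alkylation of the hydrazone azaenolate with the primary bromide forms C1–C10; the new centre C10 is racemic, which does not matter because it is enolised in step 6.

Step 4
Reactants: 8 7-(2,2-dimethylhydrazinylidene)-2,2,6-trimethylnonanenitrile
Product: 10 2,2,6-trimethyl-7-oxononanal, via N-aluminated aldimine 9 (not isolated)
Conditions: i-Bu2AlH (1.2 equiv), toluene, −78 °C; then 1 M aq. HCl, Et2O, 0 °C → rt
Reagents that add atoms: water, O
Why: Partial reduction of the hindered nitrile with i-Bu2AlH should stop at the imine while the hydrazone is inert to hydride, and one acidic hydrolysis then releases both the aldehyde (no α-hydrogen, so no self-condensation) and the ketone.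

Step 5
Reactants: 10 2,2,6-trimethyl-7-oxononanal; 11 (triphenylphosphoranylidene)acetaldehyde
Product: 12 (2E)-4,4,8-trimethyl-9-oxoundec-2-enal
Conditions: 11 (1.2 equiv), toluene, 90 °C
Reagents that add atoms: none
Why: Wittig olefination with the formyl-stabilised ylide should react with the aldehyde only, not with the ketone, and give the (E)-enal.

Step 6
Reactants: 12 (2E)-4,4,8-trimethyl-9-oxoundec-2-enal
Product: 14 (4aS,8aS)-2,5,5,8a-tetramethyl-4a,5,6,7,8,8a-hexahydronaphthalen-1(4H)-one, via Michael adduct 13 (not isolated)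
Conditions: (S)-2-[diphenyl(trimethylsilyloxy)methyl]pyrrolidine (20 mol %), PhCO2H (20 mol %), toluene (0.05 M), 40 °C
Reagents that add atoms: none
Why: Proposed new method: the secondary amine converts the enal into an E-configured iminium ion, the acid-promoted enol of the ketone attacks C5 through its more substituted terminus C10 (intramolecular Michael addition, 6-exo-trig, closing ring A), and the enamine so formed is protonated to a second iminium ion that is captured at C7 by the C8 enol (6-enolexo-exo-trig Mannich/aldol closure of ring B) before β-elimination of the amine gives the C7=C8–C9=O enone and frees the catalyst. The closest known reaction types are the diarylprolinol-ether-catalysed Michael/aldol-condensation cyclohexenone annulation of β-keto esters with enals and the Stork enamine–acrolein α,α'-annulation; new here is a simple α-branched ketone as intramolecular donor for both bonds. C5 is set by the catalyst, whose CPh2(OSiMe3) group shields one face of the s-trans iminium ion so that C10 adds to the Si face of C5 (5S), and C10 is set relative to C5 in the chair transition state of ring A, in which the enol unit (future C9) and C6 are both pseudo-equatorial and only the C10 methyl is axial, which gives the trans ring fusion (10S). The regioselectivity between the two enolisable carbons rests on ring size (C10 closes a six-membered ring, C8 would close an eight-membered one), and the quaternary C4 both forbids γ-deprotonation to a dienamine and accelerates the first closure by the gem-dimethyl effect. After the Michael step C7 lies within six-ring reach of C8 only, and the final loss of water makes the sequence irreversible.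

Step 7
Reactants: 14 (4aS,8aS)-2,5,5,8a-tetramethyl-4a,5,6,7,8,8a-hexahydronaphthalen-1(4H)-one
Product: 16 (4aS,8aS)-2,5,5,8a-tetramethyl-3,4,4a,5,6,7,8,8a-octahydronaphthalen-1-yl trifluoromethanesulfonate, via lithium enolate 15 (not isolated)
Conditions: LiBH(s-Bu)3 (1.1 equiv), THF, −78 °C; then PhNTf2 (1.2 equiv), −78 °C → rt
Reagents that add atoms: N-phenylbis(trifluoromethanesulfonimide), O=S(=O)(N(c1ccccc1)S(=O)(=O)C(F)(F)F)C(F)(F)F
Why: Conjugate hydride reduction of the β-unsubstituted enone, whose carbonyl is shielded by the quaternary C10, should give the C8=C9 enolate regiospecifically, and O-sulfonylation traps it as the tetrasubstituted enol triflate.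

Step 8
Reactants: 16 (4aS,8aS)-2,5,5,8a-tetramethyl-3,4,4a,5,6,7,8,8a-octahydronaphthalen-1-yl trifluoromethanesulfonate; 17 tributyl(ethenyl)stannane
Product: 18 (4aS,8aS)-1-ethenyl-2,5,5,8a-tetramethyl-3,4,4a,5,6,7,8,8a-octahydronaphthalene
Conditions: Pd(PPh3)4 (5 mol %), LiCl (3 equiv), THF, reflux
Reagents that add atoms: none
Why: Stille coupling of a hindered cyclohexenyl triflate with a vinylstannane, as known for 2,6,6-trimethylcyclohexenyl triflates, forms C9–C11 and leaves C8=C9 in place.

Step 9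
Reactants: 19 but-2-yne-1,4-diol
Product: 20 4-[(tert-butyldiphenylsilyl)oxy]but-2-yn-1-ol
Conditions: t-BuPh2SiCl (1 equiv), 19 (3 equiv), imidazole, DMF, 0 °C → rt
Reagents that add atoms: tert-butyl(chloro)diphenylsilane, CC(C)(C)[Si](Cl)(c1ccccc1)c1ccccc1
Why: Statistical monosilylation of the symmetrical diol used in excess supplies C25–C13–C14–C15 with the C25 oxygen protected by an acid-stable group.

Step 10
Reactants: 20 4-[(tert-butyldiphenylsilyl)oxy]but-2-yn-1-ol
Product: 21 [(4-bromobut-2-yn-1-yl)oxy](tert-butyl)diphenylsilane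
Conditions: CBr4, PPh3, CH2Cl2, 0 °C
Reagents that add atoms: tetrabromomethane, BrC(Br)(Br)Br
Why: Appel bromination converts the primary propargylic alcohol into the bromide without touching the silyl ether.

Step 11
Reactants: 22 2,2-dimethyl-1,3-dioxan-5-one; 23 (R)-1-amino-2-(methoxymethyl)pyrrolidine (RAMP)
Product: 24 (R)-N-(2,2-dimethyl-1,3-dioxan-5-ylidene)-2-(methoxymethyl)pyrrolidin-1-amine
Conditions: benzene, reflux, water separator
Reagents that add atoms: none
Why: Hydrazone condensation attaches the Enders auxiliary to the protected dihydroxyacetone unit that will become C16–C17–C20.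

Step 12
Reactants: 24 (R)-N-(2,2-dimethyl-1,3-dioxan-5-ylidene)-2-(methoxymethyl)pyrrolidin-1-amine; 21 [(4-bromobut-2-yn-1-yl)oxy](tert-butyl)diphenylsilane
Product: 26 (R)-N-[(4R)-4-{4-[(tert-butyldiphenylsilyl)oxy]but-2-yn-1-yl}-2,2-dimethyl-1,3-dioxan-5-ylidene]-2-(methoxymethyl)pyrrolidin-1-amine, via lithium azaenolate 25 (not isolated)
Conditions: t-BuLi (1.1 equiv), THF, −78 °C; then 21, −100 °C → rt
Reagents that add atoms: none
Why: Enders RAMP-hydrazone alkylation: the chelated lithium azaenolate is alkylated by the propargylic bromide on the face left open by the methoxymethylpyrrolidine unit, which with RAMP should give the (4R) centre (C16), the mirror image of the (S) outcome known for the SAMP hydrazone of this ketone.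

Step 13
Reactants: 26 (R)-N-[(4R)-4-{4-[(tert-butyldiphenylsilyl)oxy]but-2-yn-1-yl}-2,2-dimethyl-1,3-dioxan-5-ylidene]-2-(methoxymethyl)pyrrolidin-1-amine
Product: 27 (R)-N-[(4R)-4-{(2E)-4-[(tert-butyldiphenylsilyl)oxy]-3-(tributylstannyl)but-2-en-1-yl}-2,2-dimethyl-1,3-dioxan-5-ylidene]-2-(methoxymethyl)pyrrolidin-1-amine
Conditions: Bu3SnH (1.3 equiv), PdCl2(PPh3)2 (3 mol %), THF, 0 °C → rt
Reagents that add atoms: tributyltin hydride, CCCC[SnH](CCCC)CCCC
Why: Palladium-catalysed syn-hydrostannation should place tin on C13, the alkyne carbon next to the inductively withdrawing CH2OSi group and remote from the branched dioxane substituent, and the syn addition fixes CH2O cis to C15.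

Step 14
Reactants: 27 (R)-N-[(4R)-4-{(2E)-4-[(tert-butyldiphenylsilyl)oxy]-3-(tributylstannyl)but-2-en-1-yl}-2,2-dimethyl-1,3-dioxan-5-ylidene]-2-(methoxymethyl)pyrrolidin-1-amine
Product: 28 (R)-N-[(4R)-4-{(2E)-4-[(tert-butyldiphenylsilyl)oxy]-3-iodobut-2-en-1-yl}-2,2-dimethyl-1,3-dioxan-5-ylidene]-2-(methoxymethyl)pyrrolidin-1-amine
Conditions: I2 (1.05 equiv), CH2Cl2, −78 → 0 °C
Reagents that add atoms: iodine, [I][I]
Why: Iododestannylation is very fast and stereoretentive, so titration with iodine at low temperature should exchange tin for iodine without touching the hydrazone.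

Step 15
Reactants: 18 (4aS,8aS)-1-ethenyl-2,5,5,8a-tetramethyl-3,4,4a,5,6,7,8,8a-octahydronaphthalene; 28 (R)-N-[(4R)-4-{(2E)-4-[(tert-butyldiphenylsilyl)oxy]-3-iodobut-2-en-1-yl}-2,2-dimethyl-1,3-dioxan-5-ylidene]-2-(methoxymethyl)pyrrolidin-1-amine
Product: 30 RAMP hydrazone of (4R)-4-[(2Z)-3-{[(tert-butyldiphenylsilyl)oxy]methyl}-5-[(4aS,8aS)-2,5,5,8a-tetramethyl-3,4,4a,5,6,7,8,8a-octahydronaphthalen-1-yl]pent-2-en-1-yl]-2,2-dimethyl-1,3-dioxan-5-one, via B-alkyl-9-BBN 29 (not isolated)
Conditions: 9-BBN-H (9-borabicyclo[3.3.1]nonane, 1.2 equiv), THF, 0 °C → rt; then 28, Pd(dppf)Cl2 (5 mol %), AsPh3 (10 mol %), Cs2CO3 (3 equiv), DMF/THF/H2O, rt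
Reagents that add atoms: none
Why: Anti-Markovnikov hydroboration of the terminal vinyl group (the tetrasubstituted ring alkene is inert to 9-BBN-H) followed by B-alkyl Suzuki–Miyaura coupling with the unhindered vinyl iodide forms C12–C13 with retention of the alkene geometry, and hydrazone, acetal and silyl ether are stable to the aqueous base.

Step 16
Reactants: 30 RAMP hydrazone of the coupled dioxanone
Product: 31 (3R,5Z)-6-{[(tert-butyldiphenylsilyl)oxy]methyl}-1,3-dihydroxy-8-[(4aS,8aS)-2,5,5,8a-tetramethyl-3,4,4a,5,6,7,8,8a-octahydronaphthalen-1-yl]oct-5-en-2-one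
Conditions: 1 M aq. HCl, THF, 0 °C → rt
Reagents that add atoms: water, O
Why: Acid hydrolysis cleaves the hydrazone and the acetonide in one operation and leaves the tert-butyldiphenylsilyl ether; C16 is not touched, and the mild, cold conditions should keep enolisation of the α-hydroxy ketone slow.

Step 17
Reactants: 31 the dihydroxy ketone
Product: 32 (3R,5Z)-1-[(tert-butyldimethylsilyl)oxy]-6-{[(tert-butyldiphenylsilyl)oxy]methyl}-3-hydroxy-8-[(4aS,8aS)-2,5,5,8a-tetramethyl-3,4,4a,5,6,7,8,8a-octahydronaphthalen-1-yl]oct-5-en-2-one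
Conditions: t-BuMe2SiCl (1.1 equiv), imidazole, CH2Cl2, −20 → 0 °C
Reagents that add atoms: tert-butyl(chloro)dimethylsilane, CC(C)(C)[Si](C)(C)Cl
Why: Silylation of the primary C20 hydroxyl in preference to the secondary C16 hydroxyl leaves only the C16 oxygen free, so that the lactone can close in one direction only.

Step 18
Reactants: 32 the mono-protected α-hydroxy ketone; 33 (triphenylphosphoranylidene)ketene
Product: 35 (5R)-4-{[(tert-butyldimethylsilyl)oxy]methyl}-5-[(2Z)-3-{[(tert-butyldiphenylsilyl)oxy]methyl}-5-[(4aS,8aS)-2,5,5,8a-tetramethyl-3,4,4a,5,6,7,8,8a-octahydronaphthalen-1-yl]pent-2-en-1-yl]furan-2(5H)-one, via acyl ylide 34 (not isolated)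
Conditions: 33 (1.3 equiv), toluene, 90 °C
Reagents that add atoms: none
Why: The Bestmann ylide is added to by the C16 hydroxyl to give an ester-stabilised ylide that closes onto the C17 ketone by intramolecular Wittig reaction under neutral conditions, forming the butenolide without epimerising C16.

Step 19
Reactants: 35 the bis-silylated butenolide
Product: 36 16-epi-luffarin L
Conditions: HF·pyridine, pyridine/THF, 0 °C → rt
Reagents that add atoms: none
Why: Acidic fluoride removes both primary silyl ethers without base, so the butenolide and its C16 centre should survive.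

Compound list
1 | pentan-3-one | CCC(=O)CC | starting material
2 | 1,1-dimethyl-2-(pentan-3-ylidene)hydrazine | CCC(CC)=NN(C)C | intermediate
3 | 2-methylpropanenitrile | CC(C)C#N | starting material
4 | 1,3-dibromopropane | BrCCCBr | starting material
5 | lithium 2-cyanopropan-2-ide | [Li+].C[C-](C)C#N | intermediate (not isolated)
6 | 5-bromo-2,2-dimethylpentanenitrile | CC(C)(CCCBr)C#N | intermediate
7 | lithium azaenolate of 2 | CC=C(CC)N([Li])N(C)C | intermediate (not isolated)
8 | 7-(2,2-dimethylhydrazinylidene)-2,2,6-trimethylnonanenitrile (racemic, C=N isomers) | CCC(=NN(C)C)C(C)CCCC(C)(C)C#N | intermediate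
9 | N-(diisobutylalumanyl)aldimine of 10 with the hydrazone still in place | CCC(=NN(C)C)C(C)CCCC(C)(C)C=N[Al](CC(C)C)CC(C)C | intermediate (not isolated)
10 | 2,2,6-trimethyl-7-oxononanal (racemic) | CCC(=O)C(C)CCCC(C)(C)C=O | intermediate
11 | (triphenylphosphoranylidene)acetaldehyde | O=CC=P(c1ccccc1)(c1ccccc1)c1ccccc1 | starting material
12 | (2E)-4,4,8-trimethyl-9-oxoundec-2-enal (racemic) | CCC(=O)C(C)CCCC(C)(C)/C=C/C=O | intermediate
13 | 2-[(1S,2S)-2,6,6-trimethyl-2-propanoylcyclohexyl]acetaldehyde (held on the catalyst as enamine or iminium ion) | CCC(=O)[C@@]1(C)CCCC(C)(C)[C@@H]1CC=O | intermediate (not isolated)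
14 | (4aS,8aS)-2,5,5,8a-tetramethyl-4a,5,6,7,8,8a-hexahydronaphthalen-1(4H)-one | CC1=CC[C@H]2C(C)(C)CCC[C@]2(C)C1=O | intermediate
15 | lithium (4aS,8aS)-2,5,5,8a-tetramethyl-3,4,4a,5,6,7,8,8a-octahydronaphthalen-1-olate | CC1=C(O[Li])[C@@]2(C)CCCC(C)(C)[C@@H]2CC1 | intermediate (not isolated)
16 | (4aS,8aS)-2,5,5,8a-tetramethyl-3,4,4a,5,6,7,8,8a-octahydronaphthalen-1-yl trifluoromethanesulfonate | CC1=C(OS(=O)(=O)C(F)(F)F)[C@@]2(C)CCCC(C)(C)[C@@H]2CC1 | intermediate
17 | tributyl(ethenyl)stannane | C=C[Sn](CCCC)(CCCC)CCCC | starting material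
18 | (4aS,8aS)-1-ethenyl-2,5,5,8a-tetramethyl-3,4,4a,5,6,7,8,8a-octahydronaphthalene | CC1=C(C=C)[C@@]2(C)CCCC(C)(C)[C@@H]2CC1 | intermediate
19 | but-2-yne-1,4-diol | OCC#CCO | starting material
20 | 4-[(tert-butyldiphenylsilyl)oxy]but-2-yn-1-ol | OCC#CCO[Si](c1ccccc1)(c1ccccc1)C(C)(C)C | intermediate
21 | [(4-bromobut-2-yn-1-yl)oxy](tert-butyl)diphenylsilane | BrCC#CCO[Si](c1ccccc1)(c1ccccc1)C(C)(C)C | intermediate
22 | 2,2-dimethyl-1,3-dioxan-5-one | CC1(C)OCC(=O)CO1 | starting material
23 | (R)-1-amino-2-(methoxymethyl)pyrrolidine (RAMP) | COC[C@H]1CCCN1N | starting material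
24 | (R)-N-(2,2-dimethyl-1,3-dioxan-5-ylidene)-2-(methoxymethyl)pyrrolidin-1-amine | CC1(C)OCC(CO1)=NN1CCC[C@@H]1COC | intermediate
25 | lithium azaenolate of 24 | CC1(C)OCC(=CO1)N([Li])N1CCC[C@@H]1COC | intermediate (not isolated)
26 | (R)-N-[(4R)-4-{4-[(tert-butyldiphenylsilyl)oxy]but-2-yn-1-yl}-2,2-dimethyl-1,3-dioxan-5-ylidene]-2-(methoxymethyl)pyrrolidin-1-amine | CC(C)(C)[Si](c1ccccc1)(c1ccccc1)OCC#CC[C@H]1OC(C)(C)OCC1=NN1CCC[C@@H]1COC | intermediate
27 | (E)-vinylstannane: 26 with H on C14 and Bu3Sn on C13, CH2OSi cis to C15 | CCCC[Sn](CCCC)(CCCC)/C(=C/C[C@H]1OC(C)(C)OCC1=NN1CCC[C@@H]1COC)CO[Si](c1ccccc1)(c1ccccc1)C(C)(C)C | intermediate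
28 | (E)-vinyl iodide: 27 with iodine in place of tin | I/C(=C/C[C@H]1OC(C)(C)OCC1=NN1CCC[C@@H]1COC)CO[Si](c1ccccc1)(c1ccccc1)C(C)(C)C | intermediate
29 | 9-{2-[(4aS,8aS)-2,5,5,8a-tetramethyl-3,4,4a,5,6,7,8,8a-octahydronaphthalen-1-yl]ethyl}-9-borabicyclo[3.3.1]nonane | CC1=C(CCB3C4CCCC3CCC4)[C@@]2(C)CCCC(C)(C)[C@@H]2CC1 | intermediate (not isolated)
30 | RAMP hydrazone of (4R)-4-[(2Z)-3-{[(tert-butyldiphenylsilyl)oxy]methyl}-5-[(4aS,8aS)-2,5,5,8a-tetramethyl-3,4,4a,5,6,7,8,8a-octahydronaphthalen-1-yl]pent-2-en-1-yl]-2,2-dimethyl-1,3-dioxan-5-one | CC1=C(CC/C(=C/C[C@H]2OC(C)(C)OCC2=NN2CCC[C@@H]2COC)CO[Si](c2ccccc2)(c2ccccc2)C(C)(C)C)[C@@]2(C)CCCC(C)(C)[C@@H]2CC1 | intermediate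
31 | (3R,5Z)-6-{[(tert-butyldiphenylsilyl)oxy]methyl}-1,3-dihydroxy-8-[(4aS,8aS)-2,5,5,8a-tetramethyl-3,4,4a,5,6,7,8,8a-octahydronaphthalen-1-yl]oct-5-en-2-one | CC1=C(CC/C(=C/C[C@@H](O)C(=O)CO)CO[Si](c2ccccc2)(c2ccccc2)C(C)(C)C)[C@@]2(C)CCCC(C)(C)[C@@H]2CC1 | intermediate
32 | 1-O-(tert-butyldimethylsilyl) ether of 31 | CC1=C(CC/C(=C/C[C@@H](O)C(=O)CO[Si](C)(C)C(C)(C)C)CO[Si](c2ccccc2)(c2ccccc2)C(C)(C)C)[C@@]2(C)CCCC(C)(C)[C@@H]2CC1 | intermediate
33 | (triphenylphosphoranylidene)ketene | O=C=C=P(c1ccccc1)(c1ccccc1)c1ccccc1 | starting material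
34 | (triphenylphosphoranylidene)acetate ester of the C16 hydroxyl of 32 | CC1=C(CC/C(=C/C[C@@H](OC(=O)C=P(c2ccccc2)(c2ccccc2)c2ccccc2)C(=O)CO[Si](C)(C)C(C)(C)C)CO[Si](c2ccccc2)(c2ccccc2)C(C)(C)C)[C@@]2(C)CCCC(C)(C)[C@@H]2CC1 | intermediate (not isolated)
35 | (5R)-4-{[(tert-butyldimethylsilyl)oxy]methyl}-5-[(2Z)-3-{[(tert-butyldiphenylsilyl)oxy]methyl}-5-[(4aS,8aS)-2,5,5,8a-tetramethyl-3,4,4a,5,6,7,8,8a-octahydronaphthalen-1-yl]pent-2-en-1-yl]furan-2(5H)-one | CC1=C(CC/C(=C/C[C@H]2OC(=O)C=C2CO[Si](C)(C)C(C)(C)C)CO[Si](c2ccccc2)(c2ccccc2)C(C)(C)C)[C@@]2(C)CCCC(C)(C)[C@@H]2CC1 | intermediate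
36 | 16-epi-luffarin L, (5R)-4-(hydroxymethyl)-5-[(2Z)-3-(hydroxymethyl)-5-[(4aS,8aS)-2,5,5,8a-tetramethyl-3,4,4a,5,6,7,8,8a-octahydronaphthalen-1-yl]pent-2-en-1-yl]furan-2(5H)-one | CC1=C(CC/C(=C/C[C@H]2OC(=O)C=C2CO)CO)[C@@]2(C)CCCC(C)(C)[C@@H]2CC1 | target

Total step count: 19. Longest linear sequence: 12 steps (steps 1, 3, 4, 5, 6, 7, 8, 15, 16, 17, 18, 19).

Steps most likely to fail

Step 6 (Proposed new method). Enolisation of the unactivated α-branched ketone may be too slow for the Michael addition to the hindered iminium ion to outrun oligomerisation of the enal, the two faces of the iminium ion may be told apart poorly, or some cis-fused material may form. The fallback sets out from 12 and uses known enolate chemistry instead of iminium catalysis: KOt-Bu (catalytic) in t-BuOH/THF should effect the intramolecular Michael addition/aldol condensation under thermodynamic control and give the racemic trans-fused enone F1. This is resolved by preparative chromatography on a chiral stationary phase, and the (4aS,8aS) enantiomer re-enters the route as 14.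

Step 13. Tin may be delivered to C14 instead of C13, so that the iodine and later the decalin chain end on the wrong alkene carbon. The fallback sets out from 18 and comes back at 30, with regiochemistry and geometry fixed by a magnesium chelate instead of by the catalyst. Hydroboration of 18 with 9-BBN-H and iodinolysis (I2, NaOMe) would give the primary iodide (4aS,8aS)-1-(2-iodoethyl)-2,5,5,8a-tetramethyl-3,4,4a,5,6,7,8,8a-octahydronaphthalene F2. Its Grignard reagent (Mg, Et2O) is added to the magnesium alkoxide of prop-2-yn-1-ol with catalytic CuI (anti carbomagnesiation through the five-membered chelate, Duboudin type), and quenching the vinylmagnesium species with I2 gives the (2Z)-3-iodo-2-substituted prop-2-en-1-ol F3. Silylation (t-BuPh2SiCl, imidazole) gives the silyl ether F4. Iodine–lithium exchange (t-BuLi, Et2O, −78 °C) and trapping with paraformaldehyde gives, with retention, the (2Z)-allylic alcohol F5, and Appel bromination (CBr4, PPh3) gives the allylic bromide F6. F6 alkylates azaenolate 25 (made from 24 as in step 12) and gives 30 directly, so that steps 9, 10 and 13 to 15 are not needed.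

Step 5. The neopentyl aldehyde may be olefinated so slowly that the keto aldehyde closes by intramolecular aldol addition first, and the product, itself an aldehyde, may be olefinated a second time. The fallback sets out from 10 and makes the enal at the ester oxidation level. Horner–Wadsworth–Emmons reaction with triethyl phosphonoacetate (LiCl, DBU, MeCN) gives ethyl (2E)-4,4,8-trimethyl-9-oxoundec-2-enoate F7. i-Bu2AlH reduces ester and ketone to (2E)-4,4,8-trimethylundec-2-ene-1,9-diol F8, and Dess–Martin periodinane oxidises both hydroxyl groups and returns 12.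

Further compounds
F1 | step 6 | racemic trans-fused enone (both enantiomers of 14) | CC1=CC[C@H]2C(C)(C)CCC[C@]2(C)C1=O.CC1=CC[C@@H]2C(C)(C)CCC[C@@]2(C)C1=O
F2 | step 13 | (4aS,8aS)-1-(2-iodoethyl)-2,5,5,8a-tetramethyl-3,4,4a,5,6,7,8,8a-octahydronaphthalene | CC1=C(CCI)[C@@]2(C)CCCC(C)(C)[C@@H]2CC1
F3 | step 13 | (2Z)-3-iodo-2-{2-[(4aS,8aS)-2,5,5,8a-tetramethyl-3,4,4a,5,6,7,8,8a-octahydronaphthalen-1-yl]ethyl}prop-2-en-1-ol | CC1=C(CC/C(=C/I)CO)[C@@]2(C)CCCC(C)(C)[C@@H]2CC1
F4 | step 13 | tert-butyldiphenylsilyl ether of F3 | CC1=C(CC/C(=C/I)CO[Si](c2ccccc2)(c2ccccc2)C(C)(C)C)[C@@]2(C)CCCC(C)(C)[C@@H]2CC1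
F5 | step 13 | (2Z)-3-{[(tert-butyldiphenylsilyl)oxy]methyl}-5-[(4aS,8aS)-2,5,5,8a-tetramethyl-3,4,4a,5,6,7,8,8a-octahydronaphthalen-1-yl]pent-2-en-1-ol | CC1=C(CC/C(=C/CO)CO[Si](c2ccccc2)(c2ccccc2)C(C)(C)C)[C@@]2(C)CCCC(C)(C)[C@@H]2CC1
F6 | step 13 | allylic bromide from F5 | CC1=C(CC/C(=C/CBr)CO[Si](c2ccccc2)(c2ccccc2)C(C)(C)C)[C@@]2(C)CCCC(C)(C)[C@@H]2CC1
F7 | step 5 | ethyl (2E)-4,4,8-trimethyl-9-oxoundec-2-enoate | CCOC(=O)/C=C/C(C)(C)CCCC(C)C(=O)CC
F8 | step 5 | (2E)-4,4,8-trimethylundec-2-ene-1,9-diol | CCC(O)C(C)CCCC(C)(C)/C=C/CO
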